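**Plan**

- Retrosynthesis: the pyran O1–C2 bond is cut first. Then come the bond between the side-chain ketone carbon and its allylic CH2 (dithiane alkylation), the bond between the ring-bound carbonyl carbon and the alkyne (acetylide addition), the aryl–allyl bond (phenoxide prenylation) and the two cyclopentane bonds made by annulating a 2,3-dimethylsuccinimide with a C3 unit.
- Forward: the cyclopentane is built first as a meso, cis-fused bicyclic imide, desymmetrised and converted into a hydroxy dithiane (fragment 1). The aryl allylic chloride (fragment 2) is made separately and joined at the dithiane carbon. The ynol arm is added, the ketone unmasked, the ynone formed and semihydrogenated, the phenol freed, and the pyran ring closed last.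
- Enabling feature: the phenol oxygen O1 on C8a sits ortho to the C4 methylene, which is both benzylic and allylic to the C2=C3 alkene. Loss of hydride from C4 gives an ortho-quinone methide whose O1=C8a–C4a=C4–C3=C2 oxatriene closes to the pyran ring at O1–C2.
- Stereochemistry: the two quaternary centres are cis because the bicyclo[3.3.0] imide can only be cis-fused. Their absolute configuration comes from enantioselective reduction of one of the two enantiotopic imide carbonyls. The E alkene comes from SeO2 oxidation of the prenyl E-methyl, the Z enone from Lindlar reduction, and C2 from the enzyme pocket.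

Key step: step 19

Assumption: the (R)-oxazaborolidine is taken to deliver hydride to the carbonyl on the S-configured bridgehead carbon of 5; if the sense proves opposite, the (S)-catalyst is used and nothing else changes.
Assumption: a flavin oxidocyclase variant that accepts the carboxyl-free phenol 26 and closes it in the 2R sense is taken to be obtainable by screening and directed evolution of the chromene-forming synthases.

**Fragment 1: cyclopentane (steps 1–7)**

Step 1
Reactants: 1 2,3-dimethylsuccinic acid (commercial mixture of meso and racemic forms)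
Product: 2 1-benzyl-3,4-dimethylpyrrolidine-2,5-dione (cis/trans mixture)
Conditions: BnNH2, xylene, reflux, Dean–Stark trap
Reagents that add atoms: benzylamine, NCc1ccccc1
Why: Thermal condensation of a succinic acid with a primary amine (imide formation) is driven by removal of water; the configuration at C3 and C4 is irrelevant because both centres are enolised in step 2.

Step 2
Reactants: 2 1-benzyl-3,4-dimethylpyrrolidine-2,5-dione; 3 1-bromo-3-chloropropane
Product: 5 (1R,5S)-3-benzyl-1,5-dimethyl-3-azabicyclo[3.3.0]octane-2,4-dione (meso, cis-fused), via chloropropyl imide 4 (not isolated)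
Conditions: LiN(iPr)2 (1.05 equiv), THF, −78 °C; 3, −78 → 0 °C; then LiN(iPr)2 (1.2 equiv), DMPU, −78 °C → rt
Reagents that add atoms: none
Why: Two successive imide enolate C-alkylations, the second a 5-exo-tet ring closure; the chain anchored on C3 can reach the C4 enolate only from its own face, so the new ring is cis-fused and both quaternary methyl centres are set cis, which gives the meso imide whatever the diastereomer mixture of 2 and 4.

Step 3
Reactants: 5 (1R,5S)-3-benzyl-1,5-dimethyl-3-azabicyclo[3.3.0]octane-2,4-dione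
Product: 6 (1R,5S)-3-benzyl-4-hydroxy-1,5-dimethyl-3-azabicyclo[3.3.0]octan-2-one (either configuration at C4)
Conditions: (3aR)-1-methyl-3,3-diphenyltetrahydro-1H,3H-pyrrolo[1,2-c][1,3,2]oxazaborole (0.5 equiv), BH3·SMe2, THF, 0 °C → rt; then MeOH, aq. NH4Cl
Reagents that add atoms: none
Why: Oxazaborolidine-catalysed borane reduction (CBS type) of a meso N-benzyl imide is a known enantiotopic-group-selective reduction that stops at the hydroxy lactam; the catalyst selects the carbonyl on the S-configured bridgehead and thereby fixes the absolute configuration of both quaternary centres, the carbinol centre being of no consequence.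

Step 4
Reactants: 6 (1R,5S)-3-benzyl-4-hydroxy-1,5-dimethyl-3-azabicyclo[3.3.0]octan-2-one
Product: 8 (1R,5S)-1,5-dimethyl-3-oxabicyclo[3.3.0]octan-2-one, via hydroxy amide 7 (not isolated)
Conditions: NaBH4, EtOH, 0 °C → rt; then 2 M H2SO4, 1,4-dioxane, 90 °C
Reagents that add atoms: none
Why: NaBH4 reduces the hydroxy lactam through its ring-opened aldehyde form to hydroxy amide 7, and acid-promoted N-to-O acyl transfer (lactonisation, helped by the gem-disubstitution) expels benzylamine without touching a stereocentre.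

Step 5
Reactants: 8 (1R,5S)-1,5-dimethyl-3-oxabicyclo[3.3.0]octan-2-one
Product: 9 (1R,5S)-1,5-dimethyl-3-oxabicyclo[3.3.0]octan-2-ol (anomer mixture)
Conditions: i-Bu2AlH, CH2Cl2, −78 °C; aq. potassium sodium tartrate
Reagents that add atoms: none
Why: Half-reduction of a γ-lactone with i-Bu2AlH stops at the lactol because the tetrahedral aluminate is stable at −78 °C.

Step 6
Reactants: 9 (1R,5S)-1,5-dimethyl-3-oxabicyclo[3.3.0]octan-2-ol
Product: 10 [(1S,2S)-2-(2-methoxyethenyl)-1,2-dimethylcyclopentyl]methanol (E/Z mixture)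
Conditions: (methoxymethyl)triphenylphosphonium chloride (3 equiv), KOtBu (3 equiv), THF, 0 °C → 40 °C
Reagents that add atoms: (methoxymethyl)triphenylphosphonium chloride, COC[P+](c1ccccc1)(c1ccccc1)c1ccccc1.[Cl-]
Why: Wittig methoxymethylenation of the hydroxy aldehyde tautomer of a lactol is a standard one-carbon homologation; the neopentyl aldehyde cannot enolise, excess ylide covers the free hydroxyl, and the enol ether geometry is irrelevant.

Step 7
Reactants: 10 [(1S,2S)-2-(2-methoxyethenyl)-1,2-dimethylcyclopentyl]methanol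
Product: 11 {(1S,2S)-2-[(1,3-dithian-2-yl)methyl]-1,2-dimethylcyclopentyl}methanol
Conditions: HS(CH2)3SH, BF3·OEt2, CH2Cl2, −20 → 0 °C
Reagents that add atoms: propane-1,3-dithiol, SCCCS
Why: Lewis-acid-mediated thioacetalisation converts the enol ether, by way of its oxocarbenium ion or cyclic O,O-acetal, into the thermodynamically favoured open-chain 1,3-dithiane and leaves the neopentyl alcohol free.

**Fragment 2: aryl allylic chloride (steps 8–11)**

Step 8
Reactants: 12 4-methoxy-2-methylphenol; 13 prenyl bromide (1-bromo-3-methylbut-2-ene)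
Product: 14 4-methoxy-2-methyl-6-(3-methylbut-2-en-1-yl)phenol
Conditions: NaH, toluene, 0 °C; then 13, rt
Reagents that add atoms: none
Why: C-Alkylation of a sodium phenoxide by an allylic bromide in a non-polar solvent goes to the ortho position through the tight ion pair; C6 is the only free ortho site and the para position carries the methoxy group.

Step 9
Reactants: 14 4-methoxy-2-methyl-6-(3-methylbut-2-en-1-yl)phenol
Product: 15 tert-butyl[4-methoxy-2-methyl-6-(3-methylbut-2-en-1-yl)phenoxy]dimethylsilane
Conditions: TBSCl, imidazole, DMF, 40 °C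
Reagents that add atoms: tert-butyldimethylsilyl chloride, CC(C)(C)[Si](C)(C)Cl
Why: Standard silylation of a phenol; the two ortho substituents make the aryl silyl ether robust toward the organolithium steps that follow.

Step 10
Reactants: 15 tert-butyl[4-methoxy-2-methyl-6-(3-methylbut-2-en-1-yl)phenoxy]dimethylsilane
Product: 16 (2E)-4-[2-(tert-butyldimethylsilyloxy)-5-methoxy-3-methylphenyl]-2-methylbut-2-en-1-ol
Conditions: SeO2 (0.3 equiv), t-BuOOH, CH2Cl2, rt
Reagents that add atoms: selenium dioxide, O=[Se]=O (oxygen carrier); tert-butyl hydroperoxide, CC(C)(C)OO (terminal oxygen source)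
Why: SeO2 allylic oxidation (ene reaction, then [2,3]-sigmatropic shift) attacks the more substituted alkene terminus at the methyl trans to the chain, which gives the E allylic alcohol.

Step 11
Reactants: 16 (2E)-4-[2-(tert-butyldimethylsilyloxy)-5-methoxy-3-methylphenyl]-2-methylbut-2-en-1-ol
Product: 18 tert-butyl{2-[(2E)-4-chloro-3-methylbut-2-en-1-yl]-4-methoxy-6-methylphenoxy}dimethylsilane, via allylic mesylate 17 (not isolated)
Conditions: MsCl, 2,4,6-collidine, LiCl, DMF, 0 °C
Reagents that add atoms: methanesulfonyl chloride, CS(=O)(=O)Cl (kept only in 17); lithium chloride, [Li+].[Cl-]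
Why: Mesylation followed by SN2 displacement with chloride in DMF converts primary allylic alcohols into chlorides without allylic transposition or loss of alkene geometry.

**Union and end game (steps 12–19)**

Step 12
Reactants: 11 {(1S,2S)-2-[(1,3-dithian-2-yl)methyl]-1,2-dimethylcyclopentyl}methanol; 18 tert-butyl{2-[(2E)-4-chloro-3-methylbut-2-en-1-yl]-4-methoxy-6-methylphenoxy}dimethylsilane
Product: 19 {(1S,2S)-2-[(2-{(2E)-4-[2-(tert-butyldimethylsilyloxy)-5-methoxy-3-methylphenyl]-2-methylbut-2-en-1-yl}-1,3-dithian-2-yl)methyl]-1,2-dimethylcyclopentyl}methanol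
Conditions: 11, n-BuLi (2.2 equiv), THF–HMPA, −30 °C; then 18, −78 → −20 °C
Reagents that add atoms: none
Why: Corey–Seebach umpolung: the alkoxide–dithiane dianion of 11 is C-alkylated by the primary allylic chloride in an SN2 reaction, the lithium alkoxide being a far poorer nucleophile than the sulfur-stabilised carbanion.

Step 13
Reactants: 19 (the dithiane alcohol from step 12)
Product: 20 (1S,2S)-2-[(2-{(2E)-4-[2-(tert-butyldimethylsilyloxy)-5-methoxy-3-methylphenyl]-2-methylbut-2-en-1-yl}-1,3-dithian-2-yl)methyl]-1,2-dimethylcyclopentane-1-carbaldehyde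
Conditions: (COCl)2, DMSO, CH2Cl2, −78 °C; then Et3N, −78 → 0 °C
Reagents that add atoms: none
Why: Swern oxidation of the neopentyl primary alcohol gives a non-enolisable aldehyde and is compatible with the dithiane, the alkene and the aryl silyl ether.

Step 14
Reactants: 20 (the aldehyde from step 13); 21 2-methylbut-3-yn-2-ol
Product: 22 1-{(1S,2S)-2-[(2-{(2E)-4-[2-(tert-butyldimethylsilyloxy)-5-methoxy-3-methylphenyl]-2-methylbut-2-en-1-yl}-1,3-dithian-2-yl)methyl]-1,2-dimethylcyclopentyl}-4-methylpent-2-yne-1,4-diol (mixture of C1 carbinol epimers)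
Conditions: 21 (3 equiv), n-BuLi (6 equiv), THF, −78 → 0 °C; then 20, −78 → 0 °C
Reagents that add atoms: none
Why: 1,2-Addition of a lithium acetylide (here the dianion of the propargylic alcohol) to a non-enolisable aldehyde; the new carbinol centre forms without control and is erased by the oxidation in step 16.

Step 15
Reactants: 22 (the dithiane diol from step 14)
Product: 23 (4E)-6-[2-(tert-butyldimethylsilyloxy)-5-methoxy-3-methylphenyl]-1-[(1S,2S)-2-(1,4-dihydroxy-4-methylpent-2-yn-1-yl)-1,2-dimethylcyclopentyl]-4-methylhex-4-en-2-one (carbinol epimers)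
Conditions: MeI, CaCO3, MeCN–H2O (9:1), 45 °C
Reagents that add atoms: water, O
Why: Alkylative dithiane hydrolysis (S-methylation, then hydrolysis under CaCO3 buffering) frees the ketone under near-neutral conditions that leave the alkyne, the β,γ-alkene and the silyl ether alone.

Step 16
Reactants: 23 (the keto diol from step 15)
Product: 24 1-[(1S,2S)-2-{(4E)-6-[2-(tert-butyldimethylsilyloxy)-5-methoxy-3-methylphenyl]-4-methyl-2-oxohex-4-en-1-yl}-1,2-dimethylcyclopentyl]-4-hydroxy-4-methylpent-2-yn-1-one
Conditions: MnO2 (activated, excess), CH2Cl2, rt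
Reagents that add atoms: none
Why: MnO2 oxidises the activated propargylic secondary alcohol selectively, and the tertiary alcohol cannot be oxidised.

Step 17
Reactants: 24 (the ynone from step 16)
Product: 25 (2Z)-1-[(1S,2S)-2-{(4E)-6-[2-(tert-butyldimethylsilyloxy)-5-methoxy-3-methylphenyl]-4-methyl-2-oxohex-4-en-1-yl}-1,2-dimethylcyclopentyl]-4-hydroxy-4-methylpent-2-en-1-one
Conditions: H2 (1 atm), Pd on CaCO3 poisoned with Pb(OAc)2 (Lindlar catalyst), quinoline, EtOAc, rt
Reagents that add atoms: none
Why: Lindlar semihydrogenation adds H2 syn to the alkyne on the poisoned palladium surface and stops at the Z alkene; the trisubstituted alkene is not reduced.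

Step 18
Reactants: 25 (the Z enone silyl ether from step 17)
Product: 26 (2Z)-4-hydroxy-1-[(1S,2S)-2-{(4E)-6-(2-hydroxy-5-methoxy-3-methylphenyl)-4-methyl-2-oxohex-4-en-1-yl}-1,2-dimethylcyclopentyl]-4-methylpent-2-en-1-one
Conditions: Bu4NF, AcOH, THF, 0 °C
Reagents that add atoms: none
Why: Fluoride cleaves the aryl Si–O bond, and acetic acid buffering keeps the medium non-basic so that the β,γ-unsaturated ketone and the Z-hydroxy enone are not isomerised.

Step 19
Reactants: 26 (the open-chain ortho-alkenyl phenol from step 18)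
Product: 28 (2Z)-4-hydroxy-1-[(1S,2S)-2-{3-[(2R)-6-methoxy-2,8-dimethyl-2H-chromen-2-yl]-2-oxopropyl}-1,2-dimethylcyclopentyl]-4-methylpent-2-en-1-one (CNP0137762.2), via ortho-quinone methide 27 (not isolated)
Conditions: engineered FAD-dependent berberine-bridge-enzyme-like oxidocyclase (variant of a daurichromenic acid synthase selected for 26), O2 (air), catalase, citrate–phosphate buffer pH 6.0, 5% v/v DMSO, 30 °C
Reagents that add atoms: none
Why: Proposed new method: in the active site the phenol of 26 is deprotonated and the oxidised flavin cofactor accepts a hydride from C4, which gives ortho-quinone methide 27, while O2 returns the reduced flavin to its oxidised form and the H2O2 formed is destroyed by catalase. The closest known reaction type is the flavin-dependent oxidative cyclisation of ortho-prenyl-type resorcylic acids to chiral 2H-chromenes by the cannabichromenic and daurichromenic acid synthases, which has not been shown for a carboxyl-free, ketone-bearing phenol such as 26. The pyran ring closes by a thermal disrotatory oxa-6π electrocyclisation of the O1=C8a–C4a=C4–C3=C2 oxatriene, which forms the O1–C2 bond. The new stereocentre C2 (R) is set by the helical sense in which the chiral pocket folds the oxatriene, since the cyclopentane centres lie four and five bonds away and cannot bias the closure. The step needs oxidation at C4 only and a single sense of closure: the first is secured by the substrate, because C4–H is the only C–H that is at once benzylic, allylic and ortho to the phenoxide, whereas the Z-hydroxy enone, the ketone and the tertiary alcohol offer no comparably hydridic position, and the second is secured by the enzyme.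

**Compound list**

1 | 2,3-dimethylsuccinic acid (meso/racemic mixture) | CC(C(=O)O)C(C)C(=O)O | starting material
2 | 1-benzyl-3,4-dimethylpyrrolidine-2,5-dione (cis/trans mixture) | CC1C(C)C(=O)N(Cc2ccccc2)C1=O | intermediate
3 | 1-bromo-3-chloropropane | ClCCCBr | starting material
4 | 1-benzyl-3-(3-chloropropyl)-3,4-dimethylpyrrolidine-2,5-dione (diastereomer mixture) | CC1C(=O)N(Cc2ccccc2)C(=O)C1(C)CCCCl | intermediate
5 | (1R,5S)-3-benzyl-1,5-dimethyl-3-azabicyclo[3.3.0]octane-2,4-dione (meso) | O=C3[C@]1(C)CCC[C@]1(C)C(=O)N3Cc4ccccc4 | intermediate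
6 | (1R,5S)-3-benzyl-4-hydroxy-1,5-dimethyl-3-azabicyclo[3.3.0]octan-2-one (C4 epimers) | O=C3[C@]1(C)CCC[C@]1(C)C(O)N3Cc4ccccc4 | intermediate
7 | (1R,2S)-N-benzyl-2-(hydroxymethyl)-1,2-dimethylcyclopentane-1-carboxamide | O=C(NCc1ccccc1)[C@]2(C)CCC[C@]2(C)CO | intermediate
8 | (1R,5S)-1,5-dimethyl-3-oxabicyclo[3.3.0]octan-2-one | O=C3[C@]1(C)CCC[C@]1(C)CO3 | intermediate
9 | (1R,5S)-1,5-dimethyl-3-oxabicyclo[3.3.0]octan-2-ol (anomer mixture) | OC3[C@]1(C)CCC[C@]1(C)CO3 | intermediate
10 | [(1S,2S)-2-(2-methoxyethenyl)-1,2-dimethylcyclopentyl]methanol (E/Z mixture) | COC=C[C@]1(C)CCC[C@]1(C)CO | intermediate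
11 | {(1S,2S)-2-[(1,3-dithian-2-yl)methyl]-1,2-dimethylcyclopentyl}methanol | C3(SCCCS3)C[C@]1(C)CCC[C@]1(C)CO | intermediate
12 | 4-methoxy-2-methylphenol | COc1ccc(O)c(C)c1 | starting material
13 | prenyl bromide | CC(C)=CCBr | starting material
14 | 4-methoxy-2-methyl-6-(3-methylbut-2-en-1-yl)phenol | COc1cc(C)c(O)c(CC=C(C)C)c1 | intermediate
15 | tert-butyl[4-methoxy-2-methyl-6-(3-methylbut-2-en-1-yl)phenoxy]dimethylsilane | COc1cc(C)c(O[Si](C)(C)C(C)(C)C)c(CC=C(C)C)c1 | intermediate
16 | (2E)-4-[2-(tert-butyldimethylsilyloxy)-5-methoxy-3-methylphenyl]-2-methylbut-2-en-1-ol | COc1cc(C)c(O[Si](C)(C)C(C)(C)C)c(C/C=C(\C)CO)c1 | intermediate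
17 | (2E)-4-[2-(tert-butyldimethylsilyloxy)-5-methoxy-3-methylphenyl]-2-methylbut-2-en-1-yl methanesulfonate | COc1cc(C)c(O[Si](C)(C)C(C)(C)C)c(C/C=C(\C)COS(C)(=O)=O)c1 | intermediate
18 | tert-butyl{2-[(2E)-4-chloro-3-methylbut-2-en-1-yl]-4-methoxy-6-methylphenoxy}dimethylsilane | COc1cc(C)c(O[Si](C)(C)C(C)(C)C)c(C/C=C(\C)CCl)c1 | intermediate
19 | {(1S,2S)-2-[(2-{(2E)-4-[2-(tert-butyldimethylsilyloxy)-5-methoxy-3-methylphenyl]-2-methylbut-2-en-1-yl}-1,3-dithian-2-yl)methyl]-1,2-dimethylcyclopentyl}methanol | COc1cc(C)c(O[Si](C)(C)C(C)(C)C)c(C/C=C(\C)CC2(C[C@]3(C)CCC[C@]3(C)CO)SCCCS2)c1 | intermediate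
20 | (1S,2S)-2-[(2-{(2E)-4-[2-(tert-butyldimethylsilyloxy)-5-methoxy-3-methylphenyl]-2-methylbut-2-en-1-yl}-1,3-dithian-2-yl)methyl]-1,2-dimethylcyclopentane-1-carbaldehyde | COc1cc(C)c(O[Si](C)(C)C(C)(C)C)c(C/C=C(\C)CC2(C[C@]3(C)CCC[C@]3(C)C=O)SCCCS2)c1 | intermediate
21 | 2-methylbut-3-yn-2-ol | C#CC(C)(C)O | starting material
22 | 1-{(1S,2S)-2-[(2-{(2E)-4-[2-(tert-butyldimethylsilyloxy)-5-methoxy-3-methylphenyl]-2-methylbut-2-en-1-yl}-1,3-dithian-2-yl)methyl]-1,2-dimethylcyclopentyl}-4-methylpent-2-yne-1,4-diol (C1 epimers) | COc1cc(C)c(O[Si](C)(C)C(C)(C)C)c(C/C=C(\C)CC2(C[C@]3(C)CCC[C@]3(C)C(O)C#CC(C)(C)O)SCCCS2)c1 | intermediate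
23 | (4E)-6-[2-(tert-butyldimethylsilyloxy)-5-methoxy-3-methylphenyl]-1-[(1S,2S)-2-(1,4-dihydroxy-4-methylpent-2-yn-1-yl)-1,2-dimethylcyclopentyl]-4-methylhex-4-en-2-one (carbinol epimers) | COc1cc(C)c(O[Si](C)(C)C(C)(C)C)c(C/C=C(\C)CC(=O)C[C@]2(C)CCC[C@]2(C)C(O)C#CC(C)(C)O)c1 | intermediate
24 | 1-[(1S,2S)-2-{(4E)-6-[2-(tert-butyldimethylsilyloxy)-5-methoxy-3-methylphenyl]-4-methyl-2-oxohex-4-en-1-yl}-1,2-dimethylcyclopentyl]-4-hydroxy-4-methylpent-2-yn-1-one | COc1cc(C)c(O[Si](C)(C)C(C)(C)C)c(C/C=C(\C)CC(=O)C[C@]2(C)CCC[C@]2(C)C(=O)C#CC(C)(C)O)c1 | intermediate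
25 | (2Z)-1-[(1S,2S)-2-{(4E)-6-[2-(tert-butyldimethylsilyloxy)-5-methoxy-3-methylphenyl]-4-methyl-2-oxohex-4-en-1-yl}-1,2-dimethylcyclopentyl]-4-hydroxy-4-methylpent-2-en-1-one | COc1cc(C)c(O[Si](C)(C)C(C)(C)C)c(C/C=C(\C)CC(=O)C[C@]2(C)CCC[C@]2(C)C(=O)/C=C\C(C)(C)O)c1 | intermediate
26 | (2Z)-4-hydroxy-1-[(1S,2S)-2-{(4E)-6-(2-hydroxy-5-methoxy-3-methylphenyl)-4-methyl-2-oxohex-4-en-1-yl}-1,2-dimethylcyclopentyl]-4-methylpent-2-en-1-one | COc1cc(C)c(O)c(C/C=C(\C)CC(=O)C[C@]2(C)CCC[C@]2(C)C(=O)/C=C\C(C)(C)O)c1 | intermediate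
27 | (2Z)-4-hydroxy-1-[(1S,2S)-2-{(4E)-6-(3-methoxy-5-methyl-6-oxocyclohexa-2,4-dien-1-ylidene)-4-methyl-2-oxohex-4-en-1-yl}-1,2-dimethylcyclopentyl]-4-methylpent-2-en-1-one (ortho-quinone methide, side chain syn to the ring carbonyl) | COC1=C/C(=C/C=C(\C)CC(=O)C[C@]2(C)CCC[C@]2(C)C(=O)/C=C\C(C)(C)O)C(=O)C(C)=C1 | intermediate
28 | (2Z)-4-hydroxy-1-[(1S,2S)-2-{3-[(2R)-6-methoxy-2,8-dimethyl-2H-chromen-2-yl]-2-oxopropyl}-1,2-dimethylcyclopentyl]-4-methylpent-2-en-1-one | COc1cc(C)c2c(c1)C=C[C@@](C)(CC(=O)C[C@]1(C)CCC[C@]1(C)C(=O)/C=C\C(C)(C)O)O2 | target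

**Step count and risks**

Total steps: 19. Longest linear sequence: 15 (steps 1–7 and 12–19); the aryl fragment takes 4 steps (8–11).

Steps most likely to fail:

Step 19. The enzyme may fail to bind or turn over the carboxyl-free phenol, or may fold the oxatriene without a single helical sense. The fallback uses known chemistry and runs from 26 to 28. Oxidation of 26 with 2,3-dichloro-5,6-dicyano-1,4-benzoquinone in toluene at room temperature passes through the same quinone methide 27 in free solution. It should give 28 together with its C2 epimer, (2Z)-4-hydroxy-1-[(1S,2S)-2-{3-[(2S)-6-methoxy-2,8-dimethyl-2H-chromen-2-yl]-2-oxopropyl}-1,2-dimethylcyclopentyl]-4-methylpent-2-en-1-one F1. The two diastereomers would be separated by preparative HPLC, and the route is rejoined at 28.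

Step 3. Discrimination between the two enantiotopic, neopentyl-type carbonyls may be poor, or hydride transfer to them slow, so that lactone 8 arrives with low enantiomeric purity. The fallback replaces catalyst control by a resolution through covalent diastereomers and runs from 8 back to 8. Aminolysis of the scalemic lactone with (S)-1-phenylethylamine and AlMe3 in toluene at 60 °C should give (1R,2S)-2-(hydroxymethyl)-1,2-dimethyl-N-[(1S)-1-phenylethyl]cyclopentane-1-carboxamide F2. The mirror-image lactone present as contaminant gives the diastereomer (1S,2R)-2-(hydroxymethyl)-1,2-dimethyl-N-[(1S)-1-phenylethyl]cyclopentane-1-carboxamide F3. After separation by chromatography or crystallisation, heating F2 in 2 M H2SO4/1,4-dioxane should relactonise it to enantiopure 8.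

Step 12. Lithiation at the hindered dithiane carbon next to the lithium alkoxide may be incomplete, or base-induced 1,4-elimination of HCl from 18 may compete with substitution. The fallback replaces the dianion by the mono-anion of an O-protected dithiane and runs from 11 to 19. The hydroxyl of 11 is capped with Et3SiCl and imidazole in CH2Cl2 as triethyl({(1S,2S)-2-[(1,3-dithian-2-yl)methyl]-1,2-dimethylcyclopentyl}methoxy)silane F4. A single carbanion is then generated with t-BuLi in THF–HMPA at −78 °C and alkylated with 18 to give the bis-silyl ether tert-butyl{2-[(2E)-4-{2-[((1S,2S)-1,2-dimethyl-2-{[(triethylsilyl)oxy]methyl}cyclopentyl)methyl]-1,3-dithian-2-yl}-3-methylbut-2-en-1-yl]-4-methoxy-6-methylphenoxy}dimethylsilane F5. Pyridinium p-toluenesulfonate in MeOH at room temperature should remove the alkyl triethylsilyl group without touching the hindered aryl silyl ether or the dithiane, and returns 19.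

Further compounds
F1 | step 19 | (2Z)-4-hydroxy-1-[(1S,2S)-2-{3-[(2S)-6-methoxy-2,8-dimethyl-2H-chromen-2-yl]-2-oxopropyl}-1,2-dimethylcyclopentyl]-4-methylpent-2-en-1-one | COc1cc(C)c2c(c1)C=C[C@](C)(CC(=O)C[C@]1(C)CCC[C@]1(C)C(=O)/C=C\C(C)(C)O)O2
F2 | step 3 | (1R,2S)-2-(hydroxymethyl)-1,2-dimethyl-N-[(1S)-1-phenylethyl]cyclopentane-1-carboxamide | C[C@H](NC(=O)[C@]1(C)CCC[C@]1(C)CO)c1ccccc1
F3 | step 3 | (1S,2R)-2-(hydroxymethyl)-1,2-dimethyl-N-[(1S)-1-phenylethyl]cyclopentane-1-carboxamide | C[C@H](NC(=O)[C@@]1(C)CCC[C@@]1(C)CO)c1ccccc1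
F4 | step 12 | triethyl({(1S,2S)-2-[(1,3-dithian-2-yl)methyl]-1,2-dimethylcyclopentyl}methoxy)silane | C3(SCCCS3)C[C@]1(C)CCC[C@]1(C)CO[Si](CC)(CC)CC
F5 | step 12 | tert-butyl{2-[(2E)-4-{2-[((1S,2S)-1,2-dimethyl-2-{[(triethylsilyl)oxy]methyl}cyclopentyl)methyl]-1,3-dithian-2-yl}-3-methylbut-2-en-1-yl]-4-methoxy-6-methylphenoxy}dimethylsilane | COc1cc(C)c(O[Si](C)(C)C(C)(C)C)c(C/C=C(\C)CC2(C[C@]3(C)CCC[C@]3(C)CO[Si](CC)(CC)CC)SCCCS2)c1
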